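The time of reading is the setting I must carry through the reckoning: ash and larch hold the same charge and are read at 40 min and 10 min.

| setting | north | north-west | south | ash | larch |
|---|---|---|---|---|---|
| left-handed substrate | 0.26 M | 1 M | 0.51 M | 0.51 M | 0.51 M |
| right-handed substrate | 0.26 M | 1 M | 0.51 M | 0.51 M | 0.51 M |
| solid reagent | 0.306 M | 0.306 M | 0.306 M | 0.306 M | 0.306 M |
| free catalyst | 5.1 mM | 5.1 mM | 2.5 mM | 5.1 mM | 5.1 mM |
| added ligand | 5.3 mM | 5.3 mM | 5.3 mM | 5.3 mM | 5.3 mM |
| remark | run made earlier | run made earlier | run made earlier |  |  |
| time |  |  |  | 40 min | 10 min |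

- free catalyst is single-handed; left-handed substrate and right-handed substrate are mirror images of each other, charged as a racemate, each of them at the stated concentration
- as a solid, counted per litre of solution: solid reagent
- steps thought possible: partner + catalyst intermediate A -> free catalyst + left-handed product; free catalyst + added ligand <-> idle complex; free catalyst + right-handed substrate <-> catalyst intermediate B; free catalyst -> spent catalyst; solid reagent <-> partner; free catalyst + left-handed substrate <-> catalyst intermediate A; partner + catalyst intermediate B -> free catalyst + right-handed product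
- at the start none of the solid reagent is in solution
- an excess is the difference of the two amounts in percent of their sum
- an excess is below zero if the other one leads

- which one finishes higher in excess of right-handed substrate over left-handed substrate among what is left of the two ("neither" within 2 percentage points) (ash / larch / neither)
- excess of right-handed substrate over left-handed substrate among what is left of the two at the end, ash
- excess of right-handed substrate over left-handed substrate among what is left of the two at the end, larch

| run | time / min | right-handed substrate / % | left-handed substrate / % | left-handed product / % |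
|---|---|---|---|---|
| north | 2.00 | 49.6 | 49.5 | 0.6 |
| north | 6.00 | 49.6 | 48.9 | 0.7 |
| north | 12.0 | 50.2 | 46.0 | 3.5 |
| north | 15.0 | 50.2 | 44.2 | 5.2 |
| north | 25.0 | 49.5 | 38.1 | 11.4 |
| north | 30.0 | 49.9 | 35.5 | 14.0 |
| north | 40.0 | 48.6 | 29.8 | 19.5 |
| north-west | 2.00 | 49.7 | 50.0 | 0 |
| north-west | 6.00 | 49.8 | 49.6 | 0 |
| north-west | 12.0 | 50.3 | 48.3 | 1.6 |
| north-west | 15.0 | 50.0 | 47.7 | 2.9 |
| north-west | 25.0 | 49.9 | 45.5 | 4.0 |
| north-west | 30.0 | 49.4 | 44.7 | 5.3 |
| north-west | 40.0 | 49.4 | 42.8 | 7.8 |
| south | 4.00 | 50.2 | 49.4 | 0.5 |
| south | 10.0 | 49.4 | 48.9 | 0.9 |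
| south | 20.0 | 50.2 | 46.7 | 2.8 |
| south | 30.0 | 49.4 | 43.6 | 6.2 |
| south | 40.0 | 50.2 | 41.4 | 9.0 |

(scatter of a reading: 0.3 percentage points)

I read these tables column against column. In the north run the right-handed substrate goes from 49.6 % to 48.6 % while the left-handed substrate falls from 49.5 % to 29.8 %. This is a kinetic resolution, so I count the right-handed substrate as unchanged. With x of left-handed substrate gone from a charge c of each hand, the excess is E = x/(2c − x).

Down the product columns, the early rows lie flat and then the values climb in a straight line. The north run gives 0.00297 M min⁻¹ and the north-west run 0.00443 M min⁻¹, each read from its 12.0 min and 40.0 min rows. Taking the reciprocal of this rate as straight against the reciprocal of c, the saturation form, I get for c = 0.51 M the steady take-up rate r of left-handed substrate, 0.00380 M min⁻¹. The south run, with this substrate charge but half the free catalyst, climbs at 0.00316 M min⁻¹, slower than r.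

Extending the two straight lines back to zero product gives a mean lag t₀ of 5.32 min. A constant rate integrates to x = r(t − t₀), so I commit to 0.132 M and an excess of 14.8 % for ash, and 0.0178 M and 1.77 % for larch.

The forecast names ash, with 13 % (10.5 % to 15.5 %) for ash and 1.5 % (0.6 % to 3 %) for larch, holding that “supply of partner limits the rate”. Both its figures are lower than mine.

The flask gives 14.7 % for ash and 2.01 % for larch, so ash finishes higher.

    partner + catalyst intermediate A → free catalyst + left-handed product (k = 37.0 M⁻¹ min⁻¹)
    free catalyst + added ligand ⇌ idle complex, settled at all times (K = 150 M⁻¹)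
    free catalyst + right-handed substrate ⇌ catalyst intermediate B (K = 1.10 M⁻¹, k = 50.0 M⁻¹ min⁻¹)
    free catalyst → spent catalyst (k = 0.00740 min⁻¹)
    solid reagent ⇌ partner, rate k5*(cs5 - [partner]) while solid is left; crystals form when [partner] > cs5 (solubility = 0.200 M, k = 0.0290 min⁻¹)
    free catalyst + left-handed substrate ⇌ catalyst intermediate A (K = 4.70 M⁻¹, k = 110 M⁻¹ min⁻¹)
    partner + catalyst intermediate B → free catalyst + right-handed product (k = 3.10 M⁻¹ min⁻¹)

In ash the left-handed product climbs from 3.46 % at 15 min to 12.9 % at 40.0 min, which is 0.00385 M min⁻¹, close to r. On the neighbouring flask, ash read at 15 min, the same r gives x = 0.0368 M and an excess of 3.74 %. That flask shows 3.70 %.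

Readings and results were computed from invented constants.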